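If each turnover of the catalyst takes one reagent and one substrate, you can count what the birch flask has to do before asking how fast it does it.

in all of them: left-handed substrate 10 mM; right-handed substrate 10 mM

| charge | reagent | free catalyst | remark |
|---|---|---|---|
| birch | 12 mM | 50 µM | the very flask that is asked about, followed so far |
| elm | 12 mM | 100 µM | run made earlier |
| flask | 12.0 mM | 50 µM |  |

| run | time / min | left-handed product / % | left-handed substrate / % |
|---|---|---|---|
| birch | 5.00 | 2 | 49 |
| birch | 10.0 | 9 | 46 |
| birch | 15.0 | 11 | 40 |
| birch | 20.0 | 14 | 44 |
| elm | 6.00 | 10 | 41 |
| elm | 12.0 | 16 | 39 |
| elm | 30.0 | 24 | 33 |
| elm | 80.0 | 35 | 23 |

(readings scatter by 2 percentage points)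

- free catalyst is single-handed; left-handed substrate and right-handed substrate are mirror images of each other, charged as a racemate, each of them at the stated concentration
- what was read earlier has a scatter of 2 percentage points, one standard deviation
- no earlier run changes the charge of reagent; that part of a forecast is a guess

1. apparent order in reagent when 20% of the left-handed substrate and right-handed substrate together are converted (percent change of the rate of making left-handed product for one percent more reagent charged)
2. apparent order in free catalyst when 20% of the left-handed substrate and right-handed substrate together are converted (percent change of the rate of making left-handed product for one percent more free catalyst charged)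

The two substrates together come to 20.0 mM, so 20% conversion means 4.00 mM converted, which is 80.0 turnovers per free catalyst charged. Those turnovers take 4.00 mM of the reagent, the limiting reagent at 12.0 mM, and leave 8.00 mM. The reagent leverage, the charge divided by that remainder, is 1.50. At that fixed conversion, one percent more charge leaves the amount used unchanged, so the remainder grows by 1.50 percent, and if the rate is first order in [reagent] and nothing else in the rate shifts with the charge, the apparent order equals the leverage.

That first order is the weak link, since no run varies the reagent, but the elm curve gives an indirect look at it if free catalyst is taken as constant. Taking the two substrates as equal, the elm readings between 30.0 min and 80.0 min average 28.0% left-handed substrate, so the same count leaves 3.20 mM of reagent. First order in reagent and substrate then predicts 0.149 of the opening rate, and the readings, with the mean rate up to 6.00 min standing in for the opening rate, show about 0.132. With the reagent left out, the prediction is 0.560. I commit to 1.50 in reagent and, if the catalyst survives, 1 in free catalyst.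

The forecast gives 0.7 in reagent and 1 in free catalyst. It matches my catalyst order and sits lower on reagent, noting that “No run varies reagent”.

The simulation gives 1.7 in reagent and 1.2 in free catalyst, and in this flask spent catalyst already stands at 7.23% of the catalyst charged after 10.0 min.

    free catalyst → spent catalyst (k = 1.25 × 10⁻⁴ /s)
    reagent + free catalyst + left-handed substrate → free catalyst + left-handed product (k = 519 /M²/s)
    reagent + free catalyst + right-handed substrate → free catalyst + right-handed product (k = 207 /M²/s)
    left-handed substrate ⇌ right-handed substrate (k = 0.00294 /s)

A run with twice the reagent has a leverage of 1.20. With first order in [reagent], and with the substrates and free catalyst held constant, the time to that conversion goes as the logarithm of the leverage, so this run should take 0.450 of the time, and the simulation's factor is 0.429.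

Readings and results were computed on assumed constants, and the scatter is random.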